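**Retrosynthetic overview**
- Last, the C4 formyl group is made from an aryl bromide by Pd-catalysed reductive carbonylation.
- The indenone C2=C3 bond comes from a one-pot enolate dehydrogenation of a 2-azulenyl-3-methylindan-1-one.
- Key disconnection: the indanone C2–azulene C3 bond. The ketone α-carbon is turned into an electrophilic, iodine-bound enolonium and trapped by guaiazulene, so two carbons that are both nucleophilic in their normal polarity are joined.
- The bromo-indanone comes in one flask from 4-bromotoluene and crotonyl chloride (Friedel–Crafts acylation, then Nazarov closure).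
- Ring order: the benzene ring and the azulene are bought; the five-membered carbocycle is the only ring built (step 1).

Assumption: the target SMILES has no stereocentre and the aryl–azulene axis is not defined, so the compound is made as the single achiral structure given; sp3 stereocentres in intermediates are racemic and are erased in step 3.
Assumption: AlCl3, CF3SO3H and BF3·OEt2 act as acid promoters and leave their steps unchanged.

**Step 1**
Reactants: 1 4-bromotoluene; 2 (E)-but-2-enoyl chloride (crotonyl chloride)
Product: 4 rac-4-bromo-3,7-dimethylindan-1-one, via aryl propenyl ketone 3 (not isolated)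
Conditions: AlCl3 (1.3 equiv), CH2Cl2, 0 °C → rt; CH2Cl2 distilled off; CF3SO3H, 60 °C (same flask)
Reagents that add atoms: none
Why: Friedel–Crafts acylation goes ortho to the methyl group (para is blocked by Br and CH3 is the stronger director), and the aryl propenyl ketone then undergoes superacid-promoted Nazarov cyclisation at its only free ortho carbon (next to Br), which fixes the 3-methyl/4-bromo/7-methyl pattern; C3 forms racemic and is made planar later.

**Step 2 (key step)**
Reactants: 4 rac-4-bromo-3,7-dimethylindan-1-one; 5 guaiazulene (1,4-dimethyl-7-(propan-2-yl)azulene)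
Product: 8 rac-4-bromo-2-[3,8-dimethyl-5-(propan-2-yl)azulen-1-yl]-3,7-dimethylindan-1-one, via trimethylsilyl enol ether 6 (not isolated), via iodine-bound enolonium 7 (not isolated)
Conditions: 4 (1.3 equiv), Me3SiOTf, Et3N, CH2Cl2, 0 °C; transferred into PhI(OAc)2 (1.2 equiv), BF3·OEt2, CH2Cl2, −78 °C; then 5 (1.0 equiv), −78 → −40 °C
Reagents that add atoms: none
Why: Proposed new method: silylation gives the only possible enol ether (C2 is the sole enolisable carbon), PhI(OAc)2/BF3 converts it at −78 °C into the iodine-bound enolonium whose C2 is electrophilic, and guaiazulene (more nucleophilic than the indoles used in such couplings) attacks through its only free five-ring position with loss of PhI and a proton, mainly anti to the 3-methyl group (trans isomer, erased in step 3), the iodine reagent being kept substoichiometric to the enol ether so that none is left to oxidise the azulene; closest known reaction type: umpolung α-arylation of ketones via enolonium species generated from silyl enol ethers with a trivalent-iodine reagent and trapped by indoles or pyrroles.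

**Step 3**
Reactants: 8 rac-4-bromo-2-[3,8-dimethyl-5-(propan-2-yl)azulen-1-yl]-3,7-dimethylindan-1-one
Product: 11 4-bromo-2-[3,8-dimethyl-5-(propan-2-yl)azulen-1-yl]-3,7-dimethyl-1H-inden-1-one, via lithium enolate 9 (not isolated), via sulfilimine adduct 10 (not isolated)
Conditions: LiN(SiMe3)2, THF, −78 °C; then PhS(Cl)=N-t-Bu, −78 °C → rt
Reagents that add atoms: none
Why: Mukaiyama dehydrogenation: the lithium enolate is sulfinimidoylated at C2 anti to the 3-methyl group and the adduct undergoes syn-elimination with the cis C3–H through a five-membered transition state, a polar non-oxidative pathway that spares the oxidation-prone azulene and the aryl bromide and erases both stereocentres.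

**Step 4**
Reactants: 11 4-bromo-2-[3,8-dimethyl-5-(propan-2-yl)azulen-1-yl]-3,7-dimethyl-1H-inden-1-one
Product: 12 2-[3,8-dimethyl-5-(propan-2-yl)azulen-1-yl]-3,7-dimethyl-1-oxo-1H-indene-4-carbaldehyde (target CNP0233877.0)
Conditions: Pd(OAc)2 (3 mol%), n-BuP(1-adamantyl)2 (9 mol%), TMEDA, CO/H2 (1:1, 5 bar), toluene, 100 °C
Reagents that add atoms: carbon monoxide, [C-]#[O+]
Why: Pd-catalysed reductive carbonylation (formylation with synthesis gas): oxidative addition of the aryl bromide to zerovalent palladium, CO insertion and hydrogenolysis of the acylpalladium give the aldehyde, while the tetrasubstituted enone and the azulene are expected to be inert to this homogeneous, amine-buffered system.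

**Compound list**
1 | 4-bromotoluene | Cc1ccc(Br)cc1 | starting material
2 | (E)-but-2-enoyl chloride (crotonyl chloride) | C/C=C/C(=O)Cl | starting material
3 | (E)-1-(5-bromo-2-methylphenyl)but-2-en-1-one (not isolated) | C/C=C/C(=O)c1cc(Br)ccc1C | intermediate
4 | rac-4-bromo-3,7-dimethylindan-1-one | CC1CC(=O)c2c(C)ccc(Br)c21 | intermediate
5 | guaiazulene (1,4-dimethyl-7-(propan-2-yl)azulene) | c1cc(C)c2cc(C(C)C)ccc(C)c1-2 | starting material
6 | rac-[(7-bromo-1,4-dimethyl-1H-inden-3-yl)oxy]trimethylsilane (not isolated) | CC1C=C(O[Si](C)(C)C)c2c(C)ccc(Br)c21 | intermediate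
7 | rac-acetoxy(phenyl)iodanyl enolate of 4, the O-bound enolonium species (not isolated) | CC1C=C(OI(OC(C)=O)c2ccccc2)c2c(C)ccc(Br)c21 | intermediate
8 | rac-4-bromo-2-[3,8-dimethyl-5-(propan-2-yl)azulen-1-yl]-3,7-dimethylindan-1-one (trans major, cis minor) | CC1C(c2cc(C)c3cc(C(C)C)ccc(C)c2-3)C(=O)c2c(C)ccc(Br)c21 | intermediate
9 | lithium enolate of 8 (not isolated) | [Li+].[O-]C1=C(c2cc(C)c3cc(C(C)C)ccc(C)c2-3)C(C)c2c(Br)ccc(C)c21 | intermediate
10 | rac-4-bromo-2-(N-tert-butyl-S-phenylsulfinimidoyl)-2-[3,8-dimethyl-5-(propan-2-yl)azulen-1-yl]-3,7-dimethylindan-1-one (not isolated) | CC1C(c2cc(C)c3cc(C(C)C)ccc(C)c2-3)(S(=NC(C)(C)C)c2ccccc2)C(=O)c2c(C)ccc(Br)c21 | intermediate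
11 | 4-bromo-2-[3,8-dimethyl-5-(propan-2-yl)azulen-1-yl]-3,7-dimethyl-1H-inden-1-one | CC1=C(c2cc(C)c3cc(C(C)C)ccc(C)c2-3)C(=O)c2c(C)ccc(Br)c21 | intermediate
12 | 2-[3,8-dimethyl-5-(propan-2-yl)azulen-1-yl]-3,7-dimethyl-1-oxo-1H-indene-4-carbaldehyde | CC1=C(c2cc(C)c3cc(C(C)C)ccc(C)c2-3)C(=O)c2c(C)ccc(C=O)c21 | target

**Totals**
Total step count: 4. Longest linear sequence: 4 steps (1 → 4 → 8 → 11 → 12); guaiazulene 5 enters as a purchased partner in step 2.

**Steps most likely to fail**

Step 2 (key coupling). The risks are electron transfer from guaiazulene to the enolonium (azulene dimers) and loss of the C3 proton from the enolonium before capture. The fallback sets out from 4 and comes back at 11, so step 3 is then not needed. SeO2 in wet dioxane at reflux oxidises the only α-methylene of 4 to 4-bromo-3,7-dimethylindane-1,2-dione F1 (largely present as its 2-hydroxyindenone enol). F1 and guaiazulene 5 in AcOH at 50 °C undergo Friedel–Crafts hydroxyalkylation at the more electrophilic C2 carbonyl to give the tertiary carbinol rac-4-bromo-2-hydroxy-2-[3,8-dimethyl-5-(propan-2-yl)azulen-1-yl]-3,7-dimethylindan-1-one F2. In the same acid F2 ionises to the azulene-stabilised cation and loses the C3 proton to give 11.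

Step 3 (dehydrogenation). The risk is slow attack of the sulfur electrophile at the congested, azulene-bearing C2. The fallback sets out from 8 and comes back at 11. Enolate 9, made as in step 3, is quenched at −78 °C with PhSeBr to give rac-4-bromo-2-[3,8-dimethyl-5-(propan-2-yl)azulen-1-yl]-3,7-dimethyl-2-(phenylselanyl)indan-1-one F3. Oxidation with NaIO4 (NaHCO3, aqueous THF/MeOH, 0 °C → rt) gives the selenoxide F4, which undergoes syn-elimination with the cis C3–H to give 11. The weak C–Se bond and the small selenium electrophile make this a different bond-breaking manifold from the sulfilimine route.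

Step 4 (formylation). The risks are hydrodebromination and reduction of the enone or azulene under CO/H2. The fallback sets out from 11 and comes back at 12. Stille hydroxymethylation of 11 with Bu3SnCH2OH and Pd(PPh3)4 in dioxane at 90 °C gives 2-[3,8-dimethyl-5-(propan-2-yl)azulen-1-yl]-4-(hydroxymethyl)-3,7-dimethyl-1H-inden-1-one F5. MnO2 in CH2Cl2 at rt then oxidises the benzylic alcohol to the aldehyde 12 without any reducing gas.

**Further compounds**
F1 | step 2 | 4-bromo-3,7-dimethylindane-1,2-dione | CC1C(=O)C(=O)c2c(C)ccc(Br)c21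
F2 | step 2 | rac-4-bromo-2-hydroxy-2-[3,8-dimethyl-5-(propan-2-yl)azulen-1-yl]-3,7-dimethylindan-1-one | CC1C(O)(c2cc(C)c3cc(C(C)C)ccc(C)c2-3)C(=O)c2c(C)ccc(Br)c21
F3 | step 3 | rac-4-bromo-2-[3,8-dimethyl-5-(propan-2-yl)azulen-1-yl]-3,7-dimethyl-2-(phenylselanyl)indan-1-one | CC1C(c2cc(C)c3cc(C(C)C)ccc(C)c2-3)([Se]c2ccccc2)C(=O)c2c(C)ccc(Br)c21
F4 | step 3 | rac-4-bromo-2-[3,8-dimethyl-5-(propan-2-yl)azulen-1-yl]-3,7-dimethyl-2-(phenylseleninyl)indan-1-one | CC1C(c2cc(C)c3cc(C(C)C)ccc(C)c2-3)([Se](=O)c2ccccc2)C(=O)c2c(C)ccc(Br)c21
F5 | step 4 | 2-[3,8-dimethyl-5-(propan-2-yl)azulen-1-yl]-4-(hydroxymethyl)-3,7-dimethyl-1H-inden-1-one | CC1=C(c2cc(C)c3cc(C(C)C)ccc(C)c2-3)C(=O)c2c(C)ccc(CO)c21
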